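**Retrosynthetic overview** (carotenoid numbering; ring A = C1–C6 next to the C8 ketone, ring B = C1'–C6')
- Last bond: lipase acylation of the primary C19–OH of siphonaxanthin 30. C9=C10 comes from a Horner–Wadsworth–Emmons reaction of ring-A ketophosphonate 16 (C1–C9, C19) with C27 aldehyde 28 (C10–C6').
- 28: ring B is bought in (R)-α-ionone; C3' is oxidised and reduced, then the chain grows by C15 + C10 + C2 Wittig reactions.
- Enabling feature of ring A: C2 and C6 flank the quaternary C1, and C6 carries the C7–C8(=O) arm. Tying C8 back to C2 turns C2–C1–C6–C7–C8 into 4,4-dimethylcyclopentenone, with C2 as nucleophilic alpha' carbon and C6 as electrophilic beta carbon. A C3–C4–C5 enal is annulated across them in one operation (C2–C3 and C5–C6), giving a bicyclo[3.2.1]octene.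
- The temporary C2–C8 bond, then part of a bridgehead beta-diketone, is cut by methoxide (retro-Claisen). A dienol acetate moves the alkene to C5=C6, and a ketoreductase sets C3 (R).
- Ring order: ring B and the temporary five-membered ring are bought; ring A is closed in step 4; the five-membered ring is opened in step 6.

Key step: step 4

Remark: (R)-α-ionone (6R) is taken as purchasable in enantiopure form; C6' of the target derives from it unchanged.

Step 1
Reactants: 1 4,4-dimethylcyclopent-2-en-1-one
Product: 2 trimethyl[(5,5-dimethylcyclopenta-1,3-dien-2-yl)oxy]silane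
Conditions: TMSOTf, Et3N, CH2Cl2, 0 °C
Reagents that add atoms: trimethylsilyl trifluoromethanesulfonate, C[Si](C)(C)OS(=O)(=O)C(F)(F)F
Why: Soft enolisation and O-silylation of an enone; only the alpha' CH2 (future C2) can be deprotonated because the gamma carbon is quaternary, so one cross-conjugated silyl dienol ether should form.

Step 2
Reactants: 3 but-2-yn-1-ol
Product: 4 (2Z)-3-(triethylsilyl)but-2-en-1-ol
Conditions: Et3SiH, [Cp*Ru(MeCN)3]PF6 (2 mol %), CH2Cl2, 0 °C to rt
Reagents that add atoms: triethylsilane, CC[SiH](CC)CC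
Why: Ruthenium-catalysed trans-hydrosilylation of a propargylic alcohol puts silicon on the distal alkyne carbon and adds H and Si anti, which should give the Z vinylsilane with CH2OH cis to silicon.

Step 3
Reactants: 4 (2Z)-3-(triethylsilyl)but-2-en-1-ol
Product: 5 (2Z)-3-(triethylsilyl)but-2-enal
Conditions: activated MnO2, CH2Cl2, rt
Reagents that add atoms: none
Why: Allylic alcohol oxidation with MnO2 under neutral heterogeneous conditions, which should keep the Z geometry (CHO cis to silicon) that the ring closure needs.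

Step 4
Reactants: 2 trimethyl[(5,5-dimethylcyclopenta-1,3-dien-2-yl)oxy]silane; 5 (2Z)-3-(triethylsilyl)but-2-enal
Product: 8 rac-4-hydroxy-2,8,8-trimethylbicyclo[3.2.1]oct-2-en-6-one (both carbinol epimers), via aldol silyl ether 6 (not isolated), via bicyclic bis-silyl ether 7 (not isolated)
Conditions: Tf2NH (5 mol %), CH2Cl2, −78 to −20 °C; then 1 M HCl, THF, 0 °C
Reagents that add atoms: none
Why: Proposed new method: catalytic Tf2NH is converted by 2 into a silyl triflimide that promotes a Mukaiyama aldol 1,2-addition of the alpha' carbon of 2 (C2) to the aldehyde carbon of 5 (C3) and regenerates the enone in 6; silylation of that enone carbonyl makes the ring beta carbon (C6) a silyloxyallyl cation, which the vinylsilane captures at its silicon-bearing carbon (C5), the beta-silyl cation losing Et3Si+ to give 7, which acid hydrolyses to 8. The closest known reaction types are the Mukaiyama aldol reaction of enone-derived silyl dienol ethers with enals, the Hosomi–Sakurai conjugate addition of allylsilanes to Lewis-acid-activated enones and vinylsilane-terminated cation cyclisations; their union into one formal (3+3) annulation across C2 and C6 of a cyclopentenone is new. Ring A is closed by the C5–C6 bond in a 6-exo-trig attack on the enone (C7 stays outside the new ring), the vinylsilane reacting ipso with retention of the C4=C5 alkene, which gives the bicyclo[3.2.1]octene. The new stereocentres are the bridgeheads C2 and C6, which can only be cis because the three-carbon bridge spans one face of the five-membered ring, and the carbinol C3, which is not controlled; all are racemic or mixed and all are erased later (C3 in step 5, C2 in step 6, C6 in step 7), so the mixture converges. The step needs 1,2- rather than 1,4-addition to the enal, secured by the fully substituted, silylated beta carbon of 5, and ring closure through C5 rather than C4, secured by the beta-silicon effect (only attack at C5 gives a beta-silyl cation) and by the Z geometry that holds C5 within reach of C6.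

Step 5
Reactants: 8 rac-4-hydroxy-2,8,8-trimethylbicyclo[3.2.1]oct-2-en-6-one
Product: 9 rac-4,8,8-trimethylbicyclo[3.2.1]oct-3-ene-2,7-dione
Conditions: Dess–Martin periodinane, pyridine, CH2Cl2, 0 °C to rt
Reagents that add atoms: none
Why: Dess–Martin oxidation of the allylic alcohol to the enone; this merges both carbinol epimers and places the bridgehead C2 between the C3 and C8 carbonyls.

Step 6
Reactants: 9 rac-4,8,8-trimethylbicyclo[3.2.1]oct-3-ene-2,7-dione
Product: 10 rac-methyl 2-(2,6,6-trimethyl-4-oxocyclohex-2-en-1-yl)acetate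
Conditions: NaOMe (0.2 equiv), MeOH, 0 °C
Reagents that add atoms: methanol, CO
Why: Retro-Claisen cleavage of a non-enolisable bridgehead beta-diketone; methoxide should add to the strained, non-conjugated five-ring ketone (C8) and expel C2 as the cross-conjugated dienolate of the enone, which opens the temporary ring and leaves ring A with the C7H2–C8 ester.

Step 7
Reactants: 10 rac-methyl 2-(2,6,6-trimethyl-4-oxocyclohex-2-en-1-yl)acetate
Product: 11 methyl 2-(4-acetoxy-2,6,6-trimethylcyclohexa-1,3-dien-1-yl)acetate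
Conditions: isopropenyl acetate, TsOH·H2O (cat.), 90 °C, acetone distilled off
Reagents that add atoms: isopropenyl acetate, CC(=C)OC(C)=O
Why: Acid-catalysed enol acetylation under equilibrating conditions (as with steroidal enones) should give the linear dienol acetate with the tetrasubstituted C5=C6 alkene, which erases the C6 stereocentre and makes the material achiral.

Step 8
Reactants: 11 methyl 2-(4-acetoxy-2,6,6-trimethylcyclohexa-1,3-dien-1-yl)acetate
Product: 13 methyl 2-[(4R)-4-hydroxy-2,6,6-trimethylcyclohex-1-en-1-yl]acetate, via beta-gamma-unsaturated ketone 12 (not isolated)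
Conditions: Candida antarctica lipase B, (R)-selective ketoreductase, NADP+ (cat.), 2-propanol, phosphate buffer pH 7, MTBE, 30 °C
Reagents that add atoms: none
Why: Lipase hydrolysis of the enol ester releases the dienol, which ketonises by protonation at C4 to 12, and a ketoreductase (alcohol dehydrogenase class) then delivers hydride from NADPH to one face of the prochiral C3 ketone, which sets C3 (R) under enzyme control.

Step 9
Reactants: 14 dimethyl (2-hydroxyethyl)phosphonate
Product: 15 dimethyl [2-(tert-butyldimethylsilyloxy)ethyl]phosphonate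
Conditions: TBSCl, imidazole, CH2Cl2, rt
Reagents that add atoms: tert-butyldimethylsilyl chloride, CC(C)(C)[Si](C)(C)Cl
Why: Standard silylation of a primary alcohol; the silyl ether masks the future C19 hydroxyl through the phosphonate chemistry.

Step 10
Reactants: 13 methyl 2-[(4R)-4-hydroxy-2,6,6-trimethylcyclohex-1-en-1-yl]acetate; 15 dimethyl [2-(tert-butyldimethylsilyloxy)ethyl]phosphonate
Product: 16 dimethyl {1-(tert-butyldimethylsilyloxy)-4-[(4R)-4-hydroxy-2,6,6-trimethylcyclohex-1-en-1-yl]-3-oxobutan-2-yl}phosphonate (both C9 epimers)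
Conditions: 15 (3.3 equiv), n-BuLi (3.2 equiv), THF, −78 °C; then 13, −78 to −40 °C; aq. NH4Cl
Reagents that add atoms: none
Why: Claisen-type acylation of an alpha-lithio phosphonate by a methyl ester to a beta-ketophosphonate; excess reagent covers the free C3 hydroxyl and the acidic product, the low temperature should suppress beta-elimination of silyloxide, and the new C9 centre is lost in step 18.

Step 11
Reactants: 17 (R)-α-ionone
Product: 18 (R)-α-ionone ethylene ketal
Conditions: ethylene glycol, PPTS (cat.), benzene, reflux with water removal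
Reagents that add atoms: ethylene glycol, OCCO
Why: Ketalisation protects the side-chain ketone so that only the ring is oxidised and reduced in the next two steps.

Step 12
Reactants: 18 (R)-α-ionone ethylene ketal
Product: 19 (6R)-3-oxo-α-ionone ethylene ketal
Conditions: t-BuOOH, Rh2(cap)4 (dirhodium tetracaprolactamate, 1 mol %), K2CO3, CH2Cl2, rt
Reagents that add atoms: tert-butyl hydroperoxide, CC(C)(C)OO
Why: Dirhodium-catalysed allylic oxidation with tert-butyl hydroperoxide converts the ring allylic CH2 (C3') into the enone carbonyl, and the weakly basic heterogeneous conditions should leave the C6' configuration untouched.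

Step 13
Reactants: 19 (6R)-3-oxo-α-ionone ethylene ketal
Product: 21 (3R,6R)-3-hydroxy-α-ionone, via hydroxy ketal 20 (not isolated)
Conditions: (S)-2-methyl-CBS-oxazaborolidine (20 mol %), catecholborane, toluene, −78 °C; then 1 M HCl, THF, 0 °C
Reagents that add atoms: water, O
Why: Corey–Bakshi–Shibata reduction of the ring enone, with the alkenyl side as the large group, should give the (3'R) allylic alcohol (trans to the side chain) under catalyst control, and the acidic work-up hydrolyses the dioxolane.

Step 14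
Reactants: 21 (3R,6R)-3-hydroxy-α-ionone
Product: 22 (3R,6R)-3-hydroxy-9-vinyl-α-ionol (both C9 epimers)
Conditions: CH2=CHMgBr (3 equiv), THF, 0 °C
Reagents that add atoms: vinylmagnesium bromide, C=C[Mg]Br
Why: Grignard 1,2-addition to the methyl ketone as in vinyl-ionol syntheses; the new tertiary carbinol centre is a mixture and disappears in step 15.

Step 15
Reactants: 22 (3R,6R)-3-hydroxy-9-vinyl-α-ionol
Product: 23 [(2E,4E)-5-[(1R,4R)-4-hydroxy-2,6,6-trimethylcyclohex-2-en-1-yl]-3-methylpenta-2,4-dien-1-yl]triphenylphosphonium bromide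
Conditions: PPh3·HBr, MeOH, rt
Reagents that add atoms: triphenylphosphine hydrobromide, [Br-].c1ccc(cc1)[PH+](c1ccccc1)c1ccccc1
Why: Acid-promoted allylic transposition of the tertiary divinyl carbinol with capture by triphenylphosphine, the classical route to C15 Wittig salts; the conjugated E dienyl salt should form while the less ionisable secondary C3' alcohol is kept.

Step 16
Reactants: 23 C15 phosphonium bromide; 24 (2E,4E,6E)-2,7-dimethylocta-2,4,6-trienedial
Product: 25 (2E,4E,6E,8E,10E,12E)-13-[(1R,4R)-4-hydroxy-2,6,6-trimethylcyclohex-2-en-1-yl]-2,7,11-trimethyltrideca-2,4,6,8,10,12-hexaenal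
Conditions: 24 (1.5 equiv), NaOMe, MeOH/CH2Cl2, 0 °C to rt, dark
Reagents that add atoms: none
Why: Wittig olefination of one aldehyde group; excess dialdehyde limits double condensation and the conjugated ylide should give mainly the E C11'=C12' alkene, the Z isomer equilibrating on warming.

Step 17
Reactants: 25 C25 hydroxy-aldehyde; 26 (1,3-dioxolan-2-ylmethyl)triphenylphosphonium bromide
Product: 28 (2E,4E,6E,8E,10E,12E,14E)-15-[(1R,4R)-4-hydroxy-2,6,6-trimethylcyclohex-2-en-1-yl]-4,9,13-trimethylpentadeca-2,4,6,8,10,12,14-heptaenal, via C27 dioxolane 27 (not isolated)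
Conditions: NaOMe, MeOH/CH2Cl2, rt; then 1 M HCl, THF, 0 °C, dark
Reagents that add atoms: water, O
Why: Wittig two-carbon homologation with a formylmethylene equivalent followed by acetal hydrolysis, under which the new C11=C12 alkene should equilibrate to E.

Step 18
Reactants: 16 ring-A ketophosphonate; 28 C27 hydroxy-aldehyde
Product: 29 19-O-(tert-butyldimethylsilyl)siphonaxanthin
Conditions: Ba(OH)2·8H2O, THF/H2O (40:1), rt, dark, argon
Reagents that add atoms: none
Why: Horner–Wadsworth–Emmons olefination of an alpha-substituted beta-ketophosphonate; the acyl group and the polyene chain should end trans (C19 cis to C11, the required C9=C10 geometry), and the mild base spares the free hydroxyls and the beta-silyloxy group.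

Step 19
Reactants: 29 19-O-(tert-butyldimethylsilyl)siphonaxanthin
Product: 30 (3R,3'R,6'R)-siphonaxanthin
Conditions: HF·pyridine, pyridine, THF, 0 °C, dark
Reagents that add atoms: none
Why: Buffered fluoride cleavage of the primary allylic silyl ether, which the polyene and the beta,gamma-unsaturated ketone should tolerate.

Step 20
Reactants: 30 (3R,3'R,6'R)-siphonaxanthin; 31 vinyl dodecanoate
Product: 32 siphonaxanthin 19-dodecanoate (CNP0415583.1)
Conditions: Novozym 435 (immobilised Candida antarctica lipase B), MTBE, 35 °C, dark, argon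
Reagents that add atoms: none
Why: Lipase-catalysed transesterification with an irreversible vinyl ester donor; the enzyme should acylate the unhindered primary C19 hydroxyl and leave the two secondary ring hydroxyls.

**Compound list**
1 | 4,4-dimethylcyclopent-2-en-1-one | O=C1C=CC(C)(C)C1 | starting material
2 | trimethyl[(5,5-dimethylcyclopenta-1,3-dien-2-yl)oxy]silane | C[Si](C)(C)OC1=CC(C)(C)C=C1 | intermediate
3 | but-2-yn-1-ol | CC#CCO | starting material
4 | (2Z)-3-(triethylsilyl)but-2-en-1-ol | OC/C=C(/C)[Si](CC)(CC)CC | intermediate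
5 | (2Z)-3-(triethylsilyl)but-2-enal | O=C/C=C(/C)[Si](CC)(CC)CC | intermediate
6 | 4,4-dimethyl-5-[(2Z)-3-(triethylsilyl)-1-(trimethylsilyloxy)but-2-en-1-yl]cyclopent-2-en-1-one (racemic, both diastereomers) | O=C1C=CC(C)(C)C1C(O[Si](C)(C)C)/C=C(/C)[Si](CC)(CC)CC | intermediate
7 | 6-(triethylsilyloxy)-2,8,8-trimethyl-4-(trimethylsilyloxy)bicyclo[3.2.1]octa-2,6-diene (racemic, both C4 epimers) | C[Si](C)(C)OC1C=C(C)C2C=C(O[Si](CC)(CC)CC)C1C2(C)C | intermediate
8 | rac-4-hydroxy-2,8,8-trimethylbicyclo[3.2.1]oct-2-en-6-one (both carbinol epimers) | OC1C=C(C)C2CC(=O)C1C2(C)C | intermediate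
9 | rac-4,8,8-trimethylbicyclo[3.2.1]oct-3-ene-2,7-dione | O=C1C=C(C)C2CC(=O)C1C2(C)C | intermediate
10 | rac-methyl 2-(2,6,6-trimethyl-4-oxocyclohex-2-en-1-yl)acetate | COC(=O)CC1C(C)=CC(=O)CC1(C)C | intermediate
11 | methyl 2-(4-acetoxy-2,6,6-trimethylcyclohexa-1,3-dien-1-yl)acetate | COC(=O)CC1=C(C)C=C(OC(C)=O)CC1(C)C | intermediate
12 | methyl 2-(2,6,6-trimethyl-4-oxocyclohex-1-en-1-yl)acetate | COC(=O)CC1=C(C)CC(=O)CC1(C)C | intermediate
13 | methyl 2-[(4R)-4-hydroxy-2,6,6-trimethylcyclohex-1-en-1-yl]acetate | COC(=O)CC1=C(C)C[C@@H](O)CC1(C)C | intermediate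
14 | dimethyl (2-hydroxyethyl)phosphonate | COP(=O)(CCO)OC | starting material
15 | dimethyl [2-(tert-butyldimethylsilyloxy)ethyl]phosphonate | COP(=O)(CCO[Si](C)(C)C(C)(C)C)OC | intermediate
16 | dimethyl {1-(tert-butyldimethylsilyloxy)-4-[(4R)-4-hydroxy-2,6,6-trimethylcyclohex-1-en-1-yl]-3-oxobutan-2-yl}phosphonate (both C9 epimers) | COP(=O)(OC)C(CO[Si](C)(C)C(C)(C)C)C(=O)CC1=C(C)C[C@@H](O)CC1(C)C | intermediate
17 | (R)-α-ionone | CC(=O)/C=C/[C@H]1C(C)=CCCC1(C)C | starting material
18 | (R)-α-ionone ethylene ketal | CC1(OCCO1)/C=C/[C@H]1C(C)=CCCC1(C)C | intermediate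
19 | (6R)-3-oxo-α-ionone ethylene ketal | CC1(OCCO1)/C=C/[C@H]1C(C)=CC(=O)CC1(C)C | intermediate
20 | (3R,6R)-3-hydroxy-α-ionone ethylene ketal | CC1(OCCO1)/C=C/[C@H]1C(C)=C[C@H](O)CC1(C)C | intermediate
21 | (3R,6R)-3-hydroxy-α-ionone | CC(=O)/C=C/[C@H]1C(C)=C[C@H](O)CC1(C)C | intermediate
22 | (3R,6R)-3-hydroxy-9-vinyl-α-ionol (both C9 epimers) | CC(O)(C=C)/C=C/[C@H]1C(C)=C[C@H](O)CC1(C)C | intermediate
23 | [(2E,4E)-5-[(1R,4R)-4-hydroxy-2,6,6-trimethylcyclohex-2-en-1-yl]-3-methylpenta-2,4-dien-1-yl]triphenylphosphonium bromide | c1ccccc1[P+](c1ccccc1)(c1ccccc1)C/C=C(C)/C=C/[C@H]1C(C)=C[C@H](O)CC1(C)C.[Br-] | intermediate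
24 | (2E,4E,6E)-2,7-dimethylocta-2,4,6-trienedial | O=C/C(C)=C/C=C/C=C(C)/C=O | starting material
25 | (2E,4E,6E,8E,10E,12E)-13-[(1R,4R)-4-hydroxy-2,6,6-trimethylcyclohex-2-en-1-yl]-2,7,11-trimethyltrideca-2,4,6,8,10,12-hexaenal | O=C/C(C)=C/C=C/C=C(C)/C=C/C=C(C)/C=C/[C@H]1C(C)=C[C@H](O)CC1(C)C | intermediate
26 | (1,3-dioxolan-2-ylmethyl)triphenylphosphonium bromide | C1COC(O1)C[P+](c1ccccc1)(c1ccccc1)c1ccccc1.[Br-] | starting material
27 | 2-[(1E,3E,5E,7E,9E,11E,13E)-14-[(1R,4R)-4-hydroxy-2,6,6-trimethylcyclohex-2-en-1-yl]-3,8,12-trimethyltetradeca-1,3,5,7,9,11,13-heptaen-1-yl]-1,3-dioxolane | C1COC(O1)/C=C/C(C)=C/C=C/C=C(C)/C=C/C=C(C)/C=C/[C@H]1C(C)=C[C@H](O)CC1(C)C | intermediate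
28 | (2E,4E,6E,8E,10E,12E,14E)-15-[(1R,4R)-4-hydroxy-2,6,6-trimethylcyclohex-2-en-1-yl]-4,9,13-trimethylpentadeca-2,4,6,8,10,12,14-heptaenal | O=C/C=C/C(C)=C/C=C/C=C(C)/C=C/C=C(C)/C=C/[C@H]1C(C)=C[C@H](O)CC1(C)C | intermediate
29 | 19-O-(tert-butyldimethylsilyl)siphonaxanthin | CC(C)(C)[Si](C)(C)OC\C(=C/C=C/C(C)=C/C=C/C=C(C)/C=C/C=C(C)/C=C/[C@H]1C(C)=C[C@H](O)CC1(C)C)C(=O)CC1=C(C)C[C@@H](O)CC1(C)C | intermediate
30 | (3R,3'R,6'R)-siphonaxanthin (3,19,3'-trihydroxy-7,8-dihydro-β,ε-caroten-8-one) | OC\C(=C/C=C/C(C)=C/C=C/C=C(C)/C=C/C=C(C)/C=C/[C@H]1C(C)=C[C@H](O)CC1(C)C)C(=O)CC1=C(C)C[C@@H](O)CC1(C)C | intermediate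
31 | vinyl dodecanoate | CCCCCCCCCCCC(=O)OC=C | starting material
32 | siphonaxanthin 19-dodecanoate (CNP0415583.1) | CCCCCCCCCCCC(=O)OC\C(=C/C=C/C(C)=C/C=C/C=C(C)/C=C/C=C(C)/C=C/[C@H]1C(C)=C[C@H](O)CC1(C)C)C(=O)CC1=C(C)C[C@@H](O)CC1(C)C | target

**Step count:** 20 steps in total.
**Longest linear sequence:** 11 steps (3 → 4 → 5 → 8 → 9 → 10 → 11 → 13 → 16 → 29 → 30 → 32).

**Steps most likely to fail**

Step 4 (proposed new method). The vinylsilane may be too weak a nucleophile for the silyl-activated enone, may close through C4 to a five-membered ring, or the allylic silyl ether of 6 may ionise before cyclisation. The fallback forms the two bonds in two steps of known chemistry; it sets out from 2 and 3 and returns at 8. Alkyne 3 is hydroaluminated with Red-Al (NaAlH2(OCH2CH2OCH3)2) and the vinylalanate is quenched with I2 to give (2Z)-3-iodobut-2-en-1-ol F1, which MnO2 oxidises to (2Z)-3-iodobut-2-enal F2. A Mukaiyama aldol reaction of 2 with F2 (BF3·OEt2, CH2Cl2, −78 °C) gives 5-[(2Z)-1-hydroxy-3-iodobut-2-en-1-yl]-4,4-dimethylcyclopent-2-en-1-one F3. An intramolecular reductive Heck cyclisation (Pd(OAc)2, PPh3, HCO2Na, DMF, 80 °C) then closes C5–C6 by syn-carbopalladation of the enone; the palladium enolate cannot eliminate toward the bridgehead and is reduced, which gives 8.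

Step 8. The enzyme may discriminate poorly between the two faces of a ketone whose alpha-methylene arms differ only at their beta carbons, and 12 may isomerise to the conjugated enone before it is reduced. The fallback replaces asymmetric reduction by resolution; it sets out from 11 and returns at 13. NaBH4 in EtOH/THF at 0 °C reduces the dienol acetate (through 12 formed in situ) to rac-methyl 2-(4-hydroxy-2,6,6-trimethylcyclohex-1-en-1-yl)acetate F4. Lipase-catalysed acylation with vinyl acetate resolves F4: the (R) series is collected as methyl 2-[(4R)-4-acetoxy-2,6,6-trimethylcyclohex-1-en-1-yl]acetate F5 and methanolysed (K2CO3, MeOH) to 13, or, if the enzyme prefers the (S)-alcohol, as unreacted 13. The unwanted enantiomer is oxidised back to 12 with Dess–Martin periodinane and recycled.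

Step 18. Slow addition of the hindered phosphonate anion to the conjugated polyenal would give time for beta-elimination of silyloxide and for base-induced migration of the C5=C6 alkene. The fallback makes C9=C10 on a small aldehyde and ends with a Wittig reaction at C11=C12; it sets out from 16 and 25 and returns at 29. Phosphonate 16 is condensed with 2,2-dimethoxyacetaldehyde (Ba(OH)2, THF/H2O) to (3E)-3-[(tert-butyldimethylsilyloxy)methyl]-1-[(4R)-4-hydroxy-2,6,6-trimethylcyclohex-1-en-1-yl]-5,5-dimethoxypent-3-en-2-one F6. Oxalic acid on wet silica hydrolyses F6 to (2E)-3-[(tert-butyldimethylsilyloxy)methyl]-5-[(4R)-4-hydroxy-2,6,6-trimethylcyclohex-1-en-1-yl]-4-oxopent-2-enal F7. Aldehyde 25 is reduced (NaBH4, MeOH, 0 °C) to (2E,4E,6E,8E,10E,12E)-13-[(1R,4R)-4-hydroxy-2,6,6-trimethylcyclohex-2-en-1-yl]-2,7,11-trimethyltrideca-2,4,6,8,10,12-hexaen-1-ol F8, which PPh3·HBr converts into [(2E,4E,6E,8E,10E,12E)-13-[(1R,4R)-4-hydroxy-2,6,6-trimethylcyclohex-2-en-1-yl]-2,7,11-trimethyltrideca-2,4,6,8,10,12-hexaen-1-yl]triphenylphosphonium bromide F9. A Wittig reaction of F7 with F9 under neutral conditions (1,2-epoxybutane, EtOH, reflux) gives 29.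

**Further compounds**
F1 | step 4 | (2Z)-3-iodobut-2-en-1-ol | OC/C=C(/C)I
F2 | step 4 | (2Z)-3-iodobut-2-enal | O=C/C=C(/C)I
F3 | step 4 | 5-[(2Z)-1-hydroxy-3-iodobut-2-en-1-yl]-4,4-dimethylcyclopent-2-en-1-one | O=C1C=CC(C)(C)C1C(O)/C=C(/C)I
F4 | step 8 | rac-methyl 2-(4-hydroxy-2,6,6-trimethylcyclohex-1-en-1-yl)acetate | COC(=O)CC1=C(C)CC(O)CC1(C)C
F5 | step 8 | methyl 2-[(4R)-4-acetoxy-2,6,6-trimethylcyclohex-1-en-1-yl]acetate | COC(=O)CC1=C(C)C[C@@H](OC(C)=O)CC1(C)C
F6 | step 18 | (3E)-3-[(tert-butyldimethylsilyloxy)methyl]-1-[(4R)-4-hydroxy-2,6,6-trimethylcyclohex-1-en-1-yl]-5,5-dimethoxypent-3-en-2-one | CC(C)(C)[Si](C)(C)OC\C(=C/C(OC)OC)C(=O)CC1=C(C)C[C@@H](O)CC1(C)C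
F7 | step 18 | (2E)-3-[(tert-butyldimethylsilyloxy)methyl]-5-[(4R)-4-hydroxy-2,6,6-trimethylcyclohex-1-en-1-yl]-4-oxopent-2-enal | CC(C)(C)[Si](C)(C)OC\C(=C/C=O)C(=O)CC1=C(C)C[C@@H](O)CC1(C)C
F8 | step 18 | (2E,4E,6E,8E,10E,12E)-13-[(1R,4R)-4-hydroxy-2,6,6-trimethylcyclohex-2-en-1-yl]-2,7,11-trimethyltrideca-2,4,6,8,10,12-hexaen-1-ol | OC/C(C)=C/C=C/C=C(C)/C=C/C=C(C)/C=C/[C@H]1C(C)=C[C@H](O)CC1(C)C
F9 | step 18 | [(2E,4E,6E,8E,10E,12E)-13-[(1R,4R)-4-hydroxy-2,6,6-trimethylcyclohex-2-en-1-yl]-2,7,11-trimethyltrideca-2,4,6,8,10,12-hexaen-1-yl]triphenylphosphonium bromide | c1ccccc1[P+](c1ccccc1)(c1ccccc1)C/C(C)=C/C=C/C=C(C)/C=C/C=C(C)/C=C/[C@H]1C(C)=C[C@H](O)CC1(C)C.[Br-]
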